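All constants are assumed; the run is a simulation.

The split of dissolved partner between two fates, a ratio, comes first here: target by way of adduct, or quenched reagent.

starting material 0.010 M; solid reagent 7.00 mM; protic impurity 10.0 mM; time 30 s

    starting material + partner ⇌ adduct, settled at all times (K1 = 240 M⁻¹)
    adduct → target (k2 = 3.4 s⁻¹)
    solid reagent ⇌ partner, rate k3*(cs3 - [partner]) while solid is left; crystals form when [partner] > cs3 (cs3 = 5.3 mM, k3 = 0.042 s⁻¹)
    partner + protic impurity → quenched reagent (k4 = 6.4 M⁻¹ s⁻¹)

- solid, in amounts per volume of the solution: solid reagent
- at the start none of the solid reagent is in solution
- run time (flask): 30 s

- target at 30 s, in percent of the starting material charged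
- concentration of partner in solution at 30 s, in percent of saturation

Where does dissolved partner go at the start of this flask? Through the adduct balance it goes to target with a pseudo-first-order constant of 8.16 s⁻¹, and to quenched reagent with 0.0640 s⁻¹. The ratio is 128, or 2.11 powers of ten.

Which step is slow, then? Dissolution is the rate-limiting step, because its coefficient 0.042 s⁻¹ is far smaller than that first constant. The solid therefore feeds at nearly all of its full rate, 0.223 mM s⁻¹, at the start of this flask. The solid charge over that feed is 31.4 s; this is the feed time, how long the solid lasts at full feed.

And the target? The reading at 30 s comes before the feed time, so I take feed times time, less the quenched share at the starting ratio: 66.3%.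

But starting material falls, so doesn't the ratio fall with it? Yes. The feed leaves 33.2% of it at the end, which costs 0.479 of a power of ten and leaves a ratio of 42.5. Free partner then stands at feed over the target sink, 1.55% of saturation.

The forecast gives 64% of target (61% to 67%) and partner at 1.4% of saturation (1.1% to 1.8%), reasoning that “The partner is consumed almost as fast as it dissolves”. My target figure is higher than its figure, and my saturation figure is higher too.

The flask gives 64.1% of target, with partner at 1.38% of saturation. Its solid reagent at 30.0 s stands at 5.38% of its charge, against 4.60% from the feed time. A neighbouring flask, the same except for 0.0042 M of solid reagent, has a feed time of 18.8 s, shorter than 30 s. Read at 30.0 s, that neighbour holds 0% of its solid reagent and 41.6% of target, with 58.4% of the starting material left.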